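**Retrosynthetic overview**

1. The target comes from hydroquinone 24 by double O‑methylation and loss of two benzyl groups. Ring D of the flavan carries its oxygens on C5 and C8 para to each other, so it is a latent 1,4‑benzoquinone; C8a–H is the β‑carbon of the C5 enone and lies six atoms from the C2 oxygen. Ring F is therefore opened at O1–C8a, giving hydroxy‑quinone 21.
2. 21 comes from (NH4)2Ce(NO3)6 oxidation of dimethoxyarene 20. Its carbinol comes from oxazaborolidine reduction of ketone 19, and the diaryl centre (future C4) from rhodium/diene addition of boronic acid 8 to enone 18.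
3. 18 comes from Heck coupling of iodoflavanone 15 with phenyl vinyl ketone. 15 comes from rhodium/diene addition of PhB(OH)2 to chromone 13, which is iodinated at C6 and benzylated at O5 before any stereocentre exists.
4. Ring order: rings A and D are bought as arenes (9 and 1). Ring C is closed in step 5 and made stereogenic in step 8. Rings B and E arrive as phenyl groups (14 and 16). Ring F is closed last, in step 13.

Key step: step 13

Remark on labels: the flavan unit is labelled O1, C2, C3, C4, C4a, C5–C8, C8a (ring D arene, ring F pyran, ring E phenyl), also in its open‑chain precursors; the flavanone unit has rings A (arene), C (pyranone) and B (phenyl).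

Assumption: the face selection of the Ph‑bod* dienes is taken from their behaviour with 2‑cyclohexenone ((R,R) gives attack on the αre face) and from the rule that the carbonyl‑bearing α‑carbon is the element recognised; the sense is to be confirmed on the first run of steps 8 and 10, and the antipodal diene used if it is reversed.

**Route**

Step 1
Reactants: 1 2,5-dimethoxybenzaldehyde
Product: 3 2,5-dimethoxyphenol, via 2,5-dimethoxyphenyl formate 2 (not isolated)
Conditions: mCPBA, CH2Cl2, 0 °C → rt; aq NaHCO3 wash; then Et3N (cat.), MeOH, rt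
Reagents that add atoms: meta-chloroperoxybenzoic acid O=C(OO)c1cccc(Cl)c1
Why: Baeyer–Villiger (Dakin-type) oxidation in which the electron-rich aryl group migrates, followed by methanolysis of the aryl formate.

Step 2
Reactants: 3 2,5-dimethoxyphenol
Product: 4 2-(benzyloxy)-1,4-dimethoxybenzene
Conditions: BnBr, K2CO3, DMF, rt
Reagents that add atoms: benzyl bromide BrCc1ccccc1
Why: Williamson ether synthesis on the phenoxide.

Step 3
Reactants: 4 2-(benzyloxy)-1,4-dimethoxybenzene
Product: 5 1-(benzyloxy)-4-bromo-2,5-dimethoxybenzene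
Conditions: NBS, MeCN, 0 °C → rt
Reagents that add atoms: N-bromosuccinimide O=C1CCC(=O)N1Br
Why: Electrophilic aromatic bromination should go para to the benzyloxy group and ortho to one methoxy group, the only position activated by two oxygens without being flanked by two, as in the bromination of 1,2,4-trimethoxybenzene.

Step 4
Reactants: 5 1-(benzyloxy)-4-bromo-2,5-dimethoxybenzene
Product: 8 (4-benzyloxy-2,5-dimethoxyphenyl)boronic acid, via aryllithium 6 (not isolated), via lithium aryltriisopropoxyborate 7 (not isolated)
Conditions: n-BuLi, THF, −78 °C; B(OiPr)3, −78 °C → rt; aq HCl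
Reagents that add atoms: triisopropyl borate CC(C)OB(OC(C)C)OC(C)C; water O
Why: Bromine–lithium exchange, capture of the aryllithium by the borate and acid hydrolysis give the boronic acid, which has a single ortho substituent because the C8a oxygen is installed only in step 13.

Step 5
Reactants: 9 2',6'-dihydroxy-4'-methoxyacetophenone
Product: 11 5-hydroxy-7-methoxy-4H-chromen-4-one, via enaminone 10 (not isolated)
Conditions: Me2NCH(OMe)2, toluene, 90 °C; then conc. HCl, CH2Cl2, 40 °C
Reagents that add atoms: N,N-dimethylformamide dimethyl acetal COC(OC)N(C)C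
Why: Enaminone condensation at the acetyl methyl group followed by acid-promoted addition–elimination of a phenol (loss of dimethylamine) is the standard chromone synthesis, and the two phenols of 9 are equivalent, so only one chromone can form.

Step 6
Reactants: 11 5-hydroxy-7-methoxy-4H-chromen-4-one
Product: 12 5-hydroxy-6-iodo-7-methoxy-4H-chromen-4-one
Conditions: BnMe3N·ICl2, CaCO3, CH2Cl2–MeOH, rt
Reagents that add atoms: benzyltrimethylammonium dichloroiodate C[N+](C)(C)Cc1ccccc1.Cl[I-]Cl
Why: Electrophilic iodination of a chelated 5-hydroxy-7-alkoxy chromone system should go ortho to the free hydroxyl (C6), the preference known for 5-hydroxy-7-methoxyflavones with this reagent, whereas 5-O-alkyl ethers react at C8, which is why iodination precedes benzylation.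

Step 7
Reactants: 12 5-hydroxy-6-iodo-7-methoxy-4H-chromen-4-one
Product: 13 5-(benzyloxy)-6-iodo-7-methoxy-4H-chromen-4-one
Conditions: BnBr, K2CO3, DMF, 60 °C
Reagents that add atoms: benzyl bromide BrCc1ccccc1
Why: Williamson etherification of the chelated phenol is forced here, at the achiral chromone stage, because the same conditions would open a 5-hydroxyflavanone to its chalcone and erase C2.

Step 8
Reactants: 13 5-(benzyloxy)-6-iodo-7-methoxy-4H-chromen-4-one; 14 phenylboronic acid
Product: 15 (2R)-5-(benzyloxy)-6-iodo-7-methoxy-2-phenylchroman-4-one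
Conditions: [RhCl(C2H4)2]2 (2.5 mol %), (R,R)-Ph-bod* [(1R,4R)-2,5-diphenylbicyclo[2.2.2]octa-2,5-diene] (5.5 mol %), KOH (10 mol %), dioxane–H2O 10:1, 40 °C
Reagents that add atoms: none
Why: Hayashi–Miyaura rhodium/chiral diene 1,4-addition of an arylboronic acid to a chromone, in which the (R,R)-diene should expose the αre face of C3 so that phenyl is delivered to C2 from that face and gives (2R), while the hindered aryl iodide is not expected to add oxidatively to monovalent rhodium at this temperature and the excess boronic acid buffers the base.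

Step 9
Reactants: 15 (2R)-5-(benzyloxy)-6-iodo-7-methoxy-2-phenylchroman-4-one; 16 3-chloropropiophenone
Product: 18 (2R)-5-(benzyloxy)-7-methoxy-6-[(1E)-3-oxo-3-phenylprop-1-en-1-yl]-2-phenylchroman-4-one, via phenyl vinyl ketone 17 (not isolated)
Conditions: Pd(OAc)2 (10 mol %), n-Bu4NCl, NaHCO3, DMF, 70 °C
Reagents that add atoms: none
Why: Mizoroki–Heck coupling under ligand-free phase-transfer conditions with the vinyl ketone released in the flask by dehydrochlorination; syn insertion and syn β-hydride elimination give the (E)-enone, and the weak hydrogencarbonate base should leave the flavanone C2 centre intact.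

Step 10
Reactants: 18 (2R)-5-(benzyloxy)-7-methoxy-6-[(1E)-3-oxo-3-phenylprop-1-en-1-yl]-2-phenylchroman-4-one; 8 (4-benzyloxy-2,5-dimethoxyphenyl)boronic acid
Product: 19 (2R)-5-(benzyloxy)-6-[(1R)-1-(4-benzyloxy-2,5-dimethoxyphenyl)-3-oxo-3-phenylpropyl]-7-methoxy-2-phenylchroman-4-one
Conditions: Rh(acac)(C2H4)2 (5 mol %), (S,S)-Ph-bod* (6 mol %), K3PO4 (0.3 equiv), dioxane–H2O 10:1, 50 °C (8 in threefold excess)
Reagents that add atoms: none
Why: Hayashi–Miyaura 1,4-addition to a β-aryl enone under catalyst control, in which the (S,S)-diene should bind the αsi face of the (E)-enone so that the ring D aryl group reaches the β-carbon from that face and sets the (1R) centre (the future flavan C4), the remote flavanone centre having no influence.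

Step 11
Reactants: 19 (2R)-5-(benzyloxy)-6-[(1R)-1-(4-benzyloxy-2,5-dimethoxyphenyl)-3-oxo-3-phenylpropyl]-7-methoxy-2-phenylchroman-4-one
Product: 20 (2R)-5-(benzyloxy)-6-[(1R,3S)-1-(4-benzyloxy-2,5-dimethoxyphenyl)-3-hydroxy-3-phenylpropyl]-7-methoxy-2-phenylchroman-4-one
Conditions: (R)-2-methyl-CBS-oxazaborolidine (20 mol %), BH3·SMe2 (0.7 equiv), THF, −30 °C; MeOH quench
Reagents that add atoms: none
Why: Corey–Bakshi–Shibata reduction in which phenyl is the large group, so the (R)-oxazaborolidine should give the (S)-carbinol, while the flavanone carbonyl, a vinylogous ester flanked by the 5-benzyloxy group, is much less electrophilic and should be left by the limiting amount of borane.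

Step 12
Reactants: 20 (2R)-5-(benzyloxy)-6-[(1R,3S)-1-(4-benzyloxy-2,5-dimethoxyphenyl)-3-hydroxy-3-phenylpropyl]-7-methoxy-2-phenylchroman-4-one
Product: 21 2-(benzyloxy)-5-[(1S,3S)-1-[(2R)-5-(benzyloxy)-7-methoxy-4-oxo-2-phenylchroman-6-yl]-3-hydroxy-3-phenylpropyl]cyclohexa-2,5-diene-1,4-dione
Conditions: (NH4)2Ce(NO3)6 (2.5 equiv), MeCN–H2O 3:1, 0 °C, short reaction time
Reagents that add atoms: water O
Why: Oxidative demethylation of a para-dimethoxyarene by tetravalent cerium: only the 1,2,4-trioxygenated ring D is electron-rich enough to give the radical cation, water attacks the methoxy-bearing C5 and C8 and methanol is lost to leave the 2-benzyloxy-1,4-benzoquinone, while the acyl-deactivated ring A is spared; any material that already closes to chromanquinone 23 in this acidic medium is carried on, since step 13 converges on the same hydroquinone.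

Step 13
Reactants: 21 2-(benzyloxy)-5-[(1S,3S)-1-[(2R)-5-(benzyloxy)-7-methoxy-4-oxo-2-phenylchroman-6-yl]-3-hydroxy-3-phenylpropyl]cyclohexa-2,5-diene-1,4-dione
Product: 24 (2R)-5-(benzyloxy)-6-[(2S,4S)-7-(benzyloxy)-5,8-dihydroxy-2-phenylchroman-4-yl]-7-methoxy-2-phenylchroman-4-one, via oxa-Michael dienol adduct 22 (not isolated), via chromanquinone 23 (not isolated)
Conditions: camphorsulfonic acid (20 mol %), chloranil (1.1 equiv), CH2Cl2 (0.01 M), rt, argon; then aq Na2S2O4
Reagents that add atoms: none
Why: Protonation of the more basic carbonyl oxygen on C5 (the vinylogous-ester carbonyl, conjugated to the C7 benzyloxy group) makes C8a, the β-carbon of the C5 enone, electrophilic; the C2 carbinol oxygen adds there and loss of the C8a proton restores the arene as the 5,8-hydroquinone, the closest known reaction type being the acid-catalysed conjugate addition of alcohols to 1,4-benzoquinones with enolisation to the hydroquinone. Ring F closes in a 6-endo-trig mode (O1–C8a), at the only hydrogen-bearing position the three-carbon tether can reach: attack at the substituted C4a would be a reversible spiro closure that cannot re-aromatise, and C6 and C7 are out of reach. No stereocentre is created, since C8a is sp3 only in adduct 22, and the 2,4-trans relationship follows from the (1S,3S) chain of 21 because the O–H bond adds and the carbinol C–O bond is untouched. Hydroquinone 24 is a stronger reductant than 21 and would reduce unreacted 21 to an open hydroquinone that cannot cyclise, which would cap the conversion at one half; chloranil therefore keeps all open material at the quinone level (24 passing on to quinone 23), and the Na2S2O4 work-up returns 23 to 24. The step needs conjugate addition to win over ionisation of the benzylic carbinol and over tautomerisation of the C4 methine to a quinone methide, which would scramble C4; the weak non-nucleophilic acid, the absence of base and room temperature are chosen to secure this.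

Step 14
Reactants: 24 (2R)-5-(benzyloxy)-6-[(2S,4S)-7-(benzyloxy)-5,8-dihydroxy-2-phenylchroman-4-yl]-7-methoxy-2-phenylchroman-4-one
Product: 25 (2R)-5-(benzyloxy)-6-[(2S,4S)-7-(benzyloxy)-5,8-dimethoxy-2-phenylchroman-4-yl]-7-methoxy-2-phenylchroman-4-one
Conditions: MeI, K2CO3, acetone (degassed), rt → 40 °C, argon
Reagents that add atoms: iodomethane CI
Why: Williamson O-methylation of both hydroquinone hydroxyls under mild carbonate conditions, with air excluded so that 24 is not reoxidised and the temperature kept low so that the 5-O-benzyl flavanone is not opened to its chalcone.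

Step 15
Reactants: 25 (2R)-5-(benzyloxy)-6-[(2S,4S)-7-(benzyloxy)-5,8-dimethoxy-2-phenylchroman-4-yl]-7-methoxy-2-phenylchroman-4-one
Product: 26 (2R)-5-hydroxy-6-[(2S,4S)-7-hydroxy-5,8-dimethoxy-2-phenylchroman-4-yl]-7-methoxy-2-phenylchroman-4-one
Conditions: H2 (1 atm), Pd/C, EtOAc–MeOH, rt, stopped after uptake of two equivalents
Reagents that add atoms: none
Why: Hydrogenolysis of the two aryl benzyl ethers, which should be cleaved faster than the cyclic benzylic C2–O bonds of the flavan and flavanone rings and than the chelated ketone.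

**Compound list**

1 | 2,5-dimethoxybenzaldehyde | COc1ccc(OC)c(C=O)c1 | starting material
2 | 2,5-dimethoxyphenyl formate (not isolated) | COc1ccc(OC)c(OC=O)c1 | intermediate
3 | 2,5-dimethoxyphenol | COc1ccc(OC)c(O)c1 | intermediate
4 | 2-(benzyloxy)-1,4-dimethoxybenzene | COc1ccc(OC)c(OCc2ccccc2)c1 | intermediate
5 | 1-(benzyloxy)-4-bromo-2,5-dimethoxybenzene | COc1cc(OCc2ccccc2)c(OC)cc1Br | intermediate
6 | (4-benzyloxy-2,5-dimethoxyphenyl)lithium (not isolated) | COc1cc(OCc2ccccc2)c(OC)cc1[Li] | intermediate
7 | lithium (4-benzyloxy-2,5-dimethoxyphenyl)triisopropoxyborate (not isolated) | [Li+].COc1cc(OCc2ccccc2)c(OC)cc1[B-](OC(C)C)(OC(C)C)OC(C)C | intermediate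
8 | (4-benzyloxy-2,5-dimethoxyphenyl)boronic acid | COc1cc(OCc2ccccc2)c(OC)cc1B(O)O | intermediate
9 | 2',6'-dihydroxy-4'-methoxyacetophenone | COc1cc(O)c(C(C)=O)c(O)c1 | starting material
10 | (2E)-1-(2,6-dihydroxy-4-methoxyphenyl)-3-(dimethylamino)prop-2-en-1-one (not isolated) | COc1cc(O)c(C(=O)/C=C/N(C)C)c(O)c1 | intermediate
11 | 5-hydroxy-7-methoxy-4H-chromen-4-one | O=c1ccoc2cc(OC)cc(O)c12 | intermediate
12 | 5-hydroxy-6-iodo-7-methoxy-4H-chromen-4-one | O=c1ccoc2cc(OC)c(I)c(O)c12 | intermediate
13 | 5-(benzyloxy)-6-iodo-7-methoxy-4H-chromen-4-one | O=c1ccoc2cc(OC)c(I)c(OCc3ccccc3)c12 | intermediate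
14 | phenylboronic acid | OB(O)c1ccccc1 | starting material
15 | (2R)-5-(benzyloxy)-6-iodo-7-methoxy-2-phenylchroman-4-one | COc1cc2c(c(OCc3ccccc3)c1I)C(=O)C[C@H](c1ccccc1)O2 | intermediate
16 | 3-chloropropiophenone | O=C(CCCl)c1ccccc1 | starting material
17 | phenyl vinyl ketone (not isolated) | C=CC(=O)c1ccccc1 | intermediate
18 | (2R)-5-(benzyloxy)-7-methoxy-6-[(1E)-3-oxo-3-phenylprop-1-en-1-yl]-2-phenylchroman-4-one | COc1cc2c(c(OCc3ccccc3)c1/C=C/C(=O)c1ccccc1)C(=O)C[C@H](c1ccccc1)O2 | intermediate
19 | (2R)-5-(benzyloxy)-6-[(1R)-1-(4-benzyloxy-2,5-dimethoxyphenyl)-3-oxo-3-phenylpropyl]-7-methoxy-2-phenylchroman-4-one | COc1cc2c(c(OCc3ccccc3)c1[C@H](CC(=O)c1ccccc1)c1cc(OC)c(OCc3ccccc3)cc1OC)C(=O)C[C@H](c1ccccc1)O2 | intermediate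
20 | (2R)-5-(benzyloxy)-6-[(1R,3S)-1-(4-benzyloxy-2,5-dimethoxyphenyl)-3-hydroxy-3-phenylpropyl]-7-methoxy-2-phenylchroman-4-one | COc1cc2c(c(OCc3ccccc3)c1[C@H](C[C@H](O)c1ccccc1)c1cc(OC)c(OCc3ccccc3)cc1OC)C(=O)C[C@H](c1ccccc1)O2 | intermediate
21 | 2-(benzyloxy)-5-[(1S,3S)-1-[(2R)-5-(benzyloxy)-7-methoxy-4-oxo-2-phenylchroman-6-yl]-3-hydroxy-3-phenylpropyl]cyclohexa-2,5-diene-1,4-dione | COc1cc2c(c(OCc3ccccc3)c1[C@H](C[C@H](O)c1ccccc1)C1=CC(=O)C(OCc3ccccc3)=CC1=O)C(=O)C[C@H](c1ccccc1)O2 | intermediate
22 | oxa-Michael adduct of 21 before enolisation: ring F closed; C8a sp3 and undefined; C5 enol; C8 ketone; C2 and C4 arranged as in 24 (not isolated) | COc1cc2c(c(OCc3ccccc3)c1[C@@H]1C[C@@H](c3ccccc3)OC3C(=O)C(OCc4ccccc4)=CC(O)=C13)C(=O)C[C@H](c1ccccc1)O2 | intermediate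
23 | (2S,4S)-7-(benzyloxy)-4-[(2R)-5-(benzyloxy)-7-methoxy-4-oxo-2-phenylchroman-6-yl]-2-phenyl-3,4-dihydro-2H-chromene-5,8-dione (not isolated) | COc1cc2c(c(OCc3ccccc3)c1[C@@H]1C[C@@H](c3ccccc3)OC3=C1C(=O)C=C(OCc4ccccc4)C3=O)C(=O)C[C@H](c1ccccc1)O2 | intermediate
24 | (2R)-5-(benzyloxy)-6-[(2S,4S)-7-(benzyloxy)-5,8-dihydroxy-2-phenylchroman-4-yl]-7-methoxy-2-phenylchroman-4-one | COc1cc2c(c(OCc3ccccc3)c1[C@@H]1C[C@@H](c3ccccc3)Oc3c(O)c(OCc4ccccc4)cc(O)c31)C(=O)C[C@H](c1ccccc1)O2 | intermediate
25 | (2R)-5-(benzyloxy)-6-[(2S,4S)-7-(benzyloxy)-5,8-dimethoxy-2-phenylchroman-4-yl]-7-methoxy-2-phenylchroman-4-one | COc1cc2c(c(OCc3ccccc3)c1[C@@H]1C[C@@H](c3ccccc3)Oc3c(OC)c(OCc4ccccc4)cc(OC)c31)C(=O)C[C@H](c1ccccc1)O2 | intermediate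
26 | (2R)-5-hydroxy-6-[(2S,4S)-7-hydroxy-5,8-dimethoxy-2-phenylchroman-4-yl]-7-methoxy-2-phenylchroman-4-one (2,4-trans flavan) | COc1cc2c(c(O)c1[C@@H]1C[C@@H](c3ccccc3)Oc3c(OC)c(O)cc(OC)c31)C(=O)C[C@H](c1ccccc1)O2 | target

**Step count and risks**

Total step count: 15. Longest linear sequence: 11 steps (9 → 26, steps 5–15); the boronic acid branch (steps 1–4) joins at step 10.

The three steps most likely to fail:

1. Step 13 (ring F closure). The conjugate addition may be slow, because the enone that must accept the alcohol is the deactivated vinylogous-ester half of the quinone. Forcing it with stronger acid invites ionisation of the benzylic carbinol (loss of C2 configuration, or closure through the C5 oxygen) and enolisation of the C4 methine towards a quinone methide. Redox exchange between product and starting quinone may also outrun the recycling by chloranil. Fallback: set out from 20 and close the same O1–C8a bond by oxidative aryl C–O cyclisation with the hypervalent iodine reagent PhI(OCOCF3)2 in (CF3)2CHOH at 0 °C, the arene radical-cation cyclisation known for 3-arylpropanols giving chromans. The ring D radical cation should be trapped by the carbinol oxygen at C8a (ortho to the tether and to a methoxy group), and loss of a proton and a second electron re-aromatises with both methyl ethers still in place. The carbinol configuration is kept because its O–H bond reacts. This gives 25 directly and makes no compound outside the list (F0); the route is rejoined at 25, before step 15.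

2. Step 10 (rhodium addition to the hindered enone). Insertion at a β-carbon flanked by a 2,6-dioxygenated aryl group may be slow, so that protodeboronation of the electron-rich boronic acid outruns addition, and the twisted β-aryl group may erode facial discrimination. Fallback: set out from 18 and bromide 5. Aryllithium 6 (from 5, n-BuLi, THF, −78 °C) is transmetallated with CuBr·SMe2 (half an equivalent) to lithium bis(4-benzyloxy-2,5-dimethoxyphenyl)cuprate F1, which should add to the enone of 18 in Et2O–THF at −78 → −30 °C without touching either ketone. With no catalyst control this gives 19 together with (2R)-5-(benzyloxy)-6-[(1S)-1-(4-benzyloxy-2,5-dimethoxyphenyl)-3-oxo-3-phenylpropyl]-7-methoxy-2-phenylchroman-4-one F2. The two are diastereomers, because C2 of the flavanone is fixed, and are separated by chromatography; 19 rejoins the route at step 11.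

3. Step 11 (reduction of one of two aryl ketones). Hydride may also be delivered to the flavanone carbonyl, and the facial discrimination may be weak because the "small" substituent is a bulky 2,2-diarylethyl group. Fallback: set out from 15 and make the carbinol by aryl addition to an aldehyde instead of ketone reduction, so that no ketone has to be told from another.
   - Mizoroki–Heck coupling of 15 with acrolein (Pd(OAc)2, n-Bu4NCl, NaHCO3, DMF) gives (2R)-5-(benzyloxy)-7-methoxy-6-[(1E)-3-oxoprop-1-en-1-yl]-2-phenylchroman-4-one F3.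
   - Rhodium/(S,S)-Ph-bod* addition of 8 to this enal, with the same facial sense as in step 10 and a more reactive acceptor, gives (2R)-5-(benzyloxy)-6-[(1R)-1-(4-benzyloxy-2,5-dimethoxyphenyl)-3-oxopropyl]-7-methoxy-2-phenylchroman-4-one F4.
   - Catalytic enantioselective phenyl transfer from a phenylzinc reagent (PhB(OH)2/Et2Zn with a chiral amino alcohol ligand, antipode chosen for Re-face delivery) to the aldehyde, which is far more electrophilic than the flavanone ketone, gives 20, where the route is rejoined before step 12.

Further compounds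
F0 | step 13 | none | none
F1 | step 10 | lithium bis(4-benzyloxy-2,5-dimethoxyphenyl)cuprate | [Li+].COc1cc(OCc2ccccc2)c(OC)cc1[Cu-]c1cc(OC)c(OCc2ccccc2)cc1OC
F2 | step 10 | (2R)-5-(benzyloxy)-6-[(1S)-1-(4-benzyloxy-2,5-dimethoxyphenyl)-3-oxo-3-phenylpropyl]-7-methoxy-2-phenylchroman-4-one | COc1cc2c(c(OCc3ccccc3)c1[C@@H](CC(=O)c1ccccc1)c1cc(OC)c(OCc3ccccc3)cc1OC)C(=O)C[C@H](c1ccccc1)O2
F3 | step 11 | (2R)-5-(benzyloxy)-7-methoxy-6-[(1E)-3-oxoprop-1-en-1-yl]-2-phenylchroman-4-one | COc1cc2c(c(OCc3ccccc3)c1/C=C/C=O)C(=O)C[C@H](c1ccccc1)O2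
F4 | step 11 | (2R)-5-(benzyloxy)-6-[(1R)-1-(4-benzyloxy-2,5-dimethoxyphenyl)-3-oxopropyl]-7-methoxy-2-phenylchroman-4-one | COc1cc2c(c(OCc3ccccc3)c1[C@H](CC=O)c1cc(OC)c(OCc3ccccc3)cc1OC)C(=O)C[C@H](c1ccccc1)O2
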